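**Retrosynthetic overview**

1. The butenolide is bought as an intact ring (4-bromofuran-2(5H)-one) and joined last at C12–C13. The two equatorial carbinols (C2, C6) and the free C19–OH come from one dissolving-metal reduction of a 2,6-dione.
2. C8=C9, C7H2 and C1H2 come from SmI2 cleavage of a temporary γ-lactone C9–O–C(=O)–C1 in a 7-en-6-one, with loss of CO2.
3. Ring A (C1–C5, C10) is closed last by a tethered double Michael addition (formal [4+2]) of a C1–C4 β-keto enone unit across C10=C5 of a para-quinol ester: C1–C10 first (temporary lactone), then C4–C5.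
4. Enabling feature: ring B (C5–C10) is a dearomatised 4-alkyl-3,5-dimethylphenol (O on C6, methyls on C8 and C10, side chain on C9); C2=O and C6=O are 1,5-related through C1–C10–C5; C9 carries no heteroatom in the target and can hold a tethering oxygen that is later expelled.
5. Ring order: aromatic ring B (bought) → para-quinol → temporary lactone → ring A. The butenolide is never closed in the route.

Key step: step 8

Assumption: labdane numbering is used (ring A = C1–C5 + C10, ring B = C5–C10, C17 = methyl on C8, C18/C19 on C4, C20 = methyl on C10; β = face of C20, normal labdane series).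
Assumption: the sense of induction of the cinchona catalyst in step 8 has to be confirmed by experiment; the pseudoenantiomer that gives 14 is meant.

**Route**

Step 1
Reactants: 1 4-bromo-3,5-dimethylphenol; 2 potassium [2-(benzyloxy)ethyl]trifluoroborate
Product: 3 4-[2-(benzyloxy)ethyl]-3,5-dimethylphenol
Conditions: Pd(OAc)2 (5 mol %), RuPhos (10 mol %), Cs2CO3 (3 equiv), PhMe–H2O (3:1), 95 °C
Reagents that add atoms: none
Why: Suzuki–Miyaura C(sp2)–C(sp3) coupling of a primary alkyltrifluoroborate with a di-ortho-substituted aryl bromide should proceed with a bulky dialkylbiarylphosphine, the phenol being carried as its cesium phenoxide; no stereocentre is formed.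

Step 2
Reactants: 3 4-[2-(benzyloxy)ethyl]-3,5-dimethylphenol
Product: 4 4-[2-(benzyloxy)ethyl]-4-hydroxy-3,5-dimethylcyclohexa-2,5-dien-1-one (para-quinol)
Conditions: PhI(OAc)2 (1.1 equiv), MeCN–H2O (4:1), 0 °C
Reagents that add atoms: water, O
Why: Oxidative dearomatisation of a 4-alkylphenol with a hypervalent iodine reagent, in which water adds at the blocked para carbon (C9), should give the achiral para-quinol.

Step 3
Reactants: 5 benzyl propargyl ether
Product: 7 ethyl 4-(benzyloxy)but-2-ynoate, via lithium acetylide 6 (not isolated)
Conditions: n-BuLi (1.05 equiv), THF, −78 °C; ClCO2Et, −78 → 0 °C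
Reagents that add atoms: ethyl chloroformate, CCOC(=O)Cl
Why: Deprotonation of the terminal alkyne and C-acylation of the acetylide with a chloroformate is standard ynoate synthesis.

Step 4
Reactants: 7 ethyl 4-(benzyloxy)but-2-ynoate
Product: 8 ethyl (Z)-4-(benzyloxy)-3-methylbut-2-enoate
Conditions: Me2CuLi (from MeLi and CuI, 1.1 equiv), THF, −78 °C; NH4Cl (aq), −78 °C
Reagents that add atoms: lithium dimethylcuprate, [Li+].C[Cu-]C
Why: Stereospecific syn conjugate addition of a Gilman cuprate to an ynoate at low temperature, then protonation with retention, should place Me and H cis and thus CH2OBn cis to the ester (Z), the geometry that later encodes C4.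

Step 5
Reactants: 8 ethyl (Z)-4-(benzyloxy)-3-methylbut-2-enoate
Product: 9 (Z)-4-(benzyloxy)-3-methylbut-2-enoic acid
Conditions: LiOH·H2O, THF–H2O (3:1), 0 °C → rt; 1 M HCl to pH 3
Reagents that add atoms: lithium hydroxide, [Li+].[OH-]
Why: Ester saponification should leave the alkene geometry untouched, because the O-benzyl Z-acid cannot lactonise.

Step 6
Reactants: 9 (Z)-4-(benzyloxy)-3-methylbut-2-enoic acid; 10 Meldrum's acid (2,2-dimethyl-1,3-dioxane-4,6-dione)
Product: 11 5-[(Z)-4-(benzyloxy)-3-methylbut-2-enoyl]-2,2-dimethyl-1,3-dioxane-4,6-dione (acyl Meldrum's acid, present as its enol)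
Conditions: DCC (1.1 equiv), DMAP (1.5 equiv), CH2Cl2, 0 °C → rt; 1 M HCl wash
Reagents that add atoms: none
Why: Carbodiimide-mediated C-acylation of Meldrum's acid is the standard entry to acylketene precursors.

Step 7
Reactants: 4 para-quinol; 11 acyl Meldrum's acid
Product: 13 1-[2-(benzyloxy)ethyl]-2,6-dimethyl-4-oxocyclohexa-2,5-dien-1-yl (Z)-6-(benzyloxy)-5-methyl-3-oxohex-4-enoate, via acylketene 12 (not isolated)
Conditions: PhMe, 85 °C, 3 h (11 in slight excess)
Reagents that add atoms: none
Why: Thermal fragmentation of the acyl Meldrum's acid (loss of acetone and CO2) gives an acylketene that acylates even hindered tertiary alcohols, and the base-free medium should keep the β-keto ester from cyclising before the chiral catalyst is present.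

Step 8
Reactants: 13 para-quinol γ,δ-unsaturated β-keto ester
Product: 15 12,19-bis(benzyloxy)-2,6-dioxo-13,14,15,16-tetranor-5β-labd-7-ene-1α,9α-carbolactone (cis-fused tricyclic keto lactone), via mono-Michael lactone 14 (not isolated)
Conditions: quinine- or quinidine-derived 3,5-bis(trifluoromethyl)phenyl squaramide (10 mol %, the pseudoenantiomer that delivers the drawn configuration), PhMe, 0 °C → rt; then pyrrolidine (30 mol %), AcOH (60 mol %), 40 °C; aqueous work-up
Reagents that add atoms: none
Why: Proposed new method: the squaramide (H-bond donor plus quinuclidine base) should deliver C1 of the β-keto ester to C10 of one of the two enantiotopic enone arms of the achiral dienone (5-exo-trig, closes the temporary γ-lactone, gives 14), after which pyrrolidinium acetate should convert the ring-B enone of 14 into its cross-conjugated dienamine, whose C5 adds to C4 of the C2 enone (6-endo-trig, closes ring A) before hydrolysis, the sum being a tethered stepwise [4+2] of the C1–C4 unit across C10=C5. The closest known reactions are bifunctional-amine-catalysed desymmetrising intramolecular Michael additions of 1,3-dicarbonyls to 4,4-disubstituted cyclohexadienones, α′-Michael additions of cyclohexenones through cross-conjugated dienamines, and base-mediated double-Michael annulations of γ,δ-unsaturated β-keto esters with cyclohexenones; what is new is the ester tether through the quinol oxygen, the relay in one flask and the formation of two quaternary carbons (C10, C4). An amine rather than a base closes the second bond because a base would stop at the stable C1 enolate of 14, which switches off the C2 enone, whereas the neutral dienamine leaves the 2-acyl lactone in its keto form. Stereocontrol: C10 (and the now stereogenic C9) by the catalyst's choice of arm, with C1 entering syn to the tethering oxygen so that C20 ends anti to it; C1 by the lactone, which allows only the all-cis fusion; C4 by the (Z) enone geometry combined with the compact synclinal (endo) approach under ring B, which places CH2OBn on the face of C20; C5 by suprafacial closure, which gives the cis-fused 5β-H ketone that step 9 corrects. The step needs arm selectivity (catalyst), reaction at C5 rather than C7 (C7 is sp2, C5 is the only α′ position), attack at C4 (the only ketone-activated β-carbon) and retention of the enone geometry (no strong acid or base present).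

Step 9
Reactants: 15 cis-fused tricyclic keto lactone
Product: 17 12,19-bis(benzyloxy)-2,6-dioxo-13,14,15,16-tetranorlabd-7-ene-1α,9α-carbolactone (5α-H, trans-fused), via dilithium dienolate 16 (not isolated)
Conditions: LiN(i-Pr)2 (2.5 equiv), THF, −78 → −40 °C; AcOH (5 equiv) in THF, −78 °C
Reagents that add atoms: none
Why: Irreversible double deprotonation (C1–H, then the only α′-H at C5) followed by kinetic C-protonation of the cross-conjugated dienolate should occur from the α face, because the β face of C5 is screened by the flanking axial C20 methyl and C19 CH2OBn (the usual facial bias of Δ5 systems with an angular methyl), giving the trans-fused ketone, while C1 can only return to the lactone-compatible configuration.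

Step 10
Reactants: 17 trans-fused tricyclic keto lactone
Product: 19 12,19-bis(benzyloxy)-13,14,15,16-tetranorlabd-8-ene-2,6-dione, via β-keto acid 18 (not isolated)
Conditions: SmI2 (2.5 equiv), THF–MeOH (10:1), −78 °C; pH 7 buffer; then PhMe, 40 °C
Reagents that add atoms: none
Why: SmI2 reduction of a γ-acyloxy enone (vinylogous α-acyloxy ketone) should expel the C9 carboxylate, kinetic α-protonation (C7) of the samarium dienolate should give the β,γ-unsaturated ketone with the tetrasubstituted C8=C9 alkene, and the liberated β-keto acid should lose CO2 to leave C1H2, with C4, C5 and C10 untouched.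

Step 11
Reactants: 19 bis(benzyloxy) 2,6-dione
Product: 20 13,14,15,16-tetranorlabd-8-ene-2α,6α,12,19-tetrol
Conditions: Li (20 equiv), NH3(l)–THF, t-BuOH (4 equiv), −78 → −40 °C (19 added to the metal solution); solid NH4Cl
Reagents that add atoms: none
Why: Dissolving-metal reduction should convert both ketones into the thermodynamically preferred equatorial alcohols (2α and 6α; each axial epimer would be syn-diaxial to C19 and C20, which is also why hydride reagents would give the wrong epimers) and cleave both benzyl ethers in the same operation, the isolated tetrasubstituted alkene being inert.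

Step 12
Reactants: 20 tetrol
Product: 21 12-iodo-13,14,15,16-tetranorlabd-8-ene-2α,6α,19-triol
Conditions: I2 (1.2 equiv), PPh3 (1.2 equiv), imidazole (2.5 equiv), THF–MeCN, 0 °C
Reagents that add atoms: iodine, II
Why: Appel iodination should be selective for the unhindered primary C12 alcohol, since the neopentyl C19 and the two secondary alcohols resist SN2 displacement at 0 °C.

Step 13
Reactants: 21 C12 iodide; 22 4-bromofuran-2(5H)-one
Product: 23 2α,6α,19-trihydroxylabda-8,13-dien-15,16-olide (target, CNP0387838.1)
Conditions: NiBr2(dme) (10 mol %), 4,4′-di-tert-butyl-2,2′-bipyridine (10 mol %), Zn dust (2 equiv), DMA, 25 °C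
Reagents that add atoms: none
Why: Nickel-catalysed reductive cross-electrophile coupling of a primary alkyl iodide with an alkenyl bromide tolerates free hydroxyls and should join C12 to C13 of the preformed butenolide ring without touching any stereocentre.

**Compound list**

1 | 4-bromo-3,5-dimethylphenol | Cc1cc(O)cc(C)c1Br | starting material
2 | potassium [2-(benzyloxy)ethyl]trifluoroborate | [K+].F[B-](F)(F)CCOCc1ccccc1 | starting material
3 | 4-[2-(benzyloxy)ethyl]-3,5-dimethylphenol | Cc1cc(O)cc(C)c1CCOCc1ccccc1 | intermediate
4 | 4-[2-(benzyloxy)ethyl]-4-hydroxy-3,5-dimethylcyclohexa-2,5-dien-1-one | CC1=CC(=O)C=C(C)C1(O)CCOCc1ccccc1 | intermediate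
5 | benzyl propargyl ether | C#CCOCc1ccccc1 | starting material
6 | lithium acetylide of 5 | [Li+].[C-]#CCOCc1ccccc1 | intermediate
7 | ethyl 4-(benzyloxy)but-2-ynoate | CCOC(=O)C#CCOCc1ccccc1 | intermediate
8 | ethyl (Z)-4-(benzyloxy)-3-methylbut-2-enoate | CCOC(=O)/C=C(C)\COCc1ccccc1 | intermediate
9 | (Z)-4-(benzyloxy)-3-methylbut-2-enoic acid | OC(=O)/C=C(C)\COCc1ccccc1 | intermediate
10 | Meldrum's acid | CC1(C)OC(=O)CC(=O)O1 | starting material
11 | 5-[(Z)-4-(benzyloxy)-3-methylbut-2-enoyl]-2,2-dimethyl-1,3-dioxane-4,6-dione (drawn as keto tautomer) | CC1(C)OC(=O)C(C(=O)/C=C(C)\COCc2ccccc2)C(=O)O1 | intermediate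
12 | [(Z)-4-(benzyloxy)-3-methylbut-2-enoyl]ketene | O=C=CC(=O)/C=C(C)\COCc1ccccc1 | intermediate
13 | 1-[2-(benzyloxy)ethyl]-2,6-dimethyl-4-oxocyclohexa-2,5-dien-1-yl (Z)-6-(benzyloxy)-5-methyl-3-oxohex-4-enoate | CC1=CC(=O)C=C(C)C1(CCOCc1ccccc1)OC(=O)CC(=O)/C=C(C)\COCc1ccccc1 | intermediate
14 | mono-Michael adduct: cis-fused γ-lactone (C9α–O, C1α–C10), 10β-methyl, ring B as 7-en-6-one with C5H2, C1 carrying the (Z)-enoyl chain | CC1=CC(=O)C[C@]2(C)[C@H](C(=O)/C=C(C)\COCc3ccccc3)C(=O)O[C@]12CCOCc4ccccc4 | intermediate
15 | 12,19-bis(benzyloxy)-2,6-dioxo-13,14,15,16-tetranor-5β-labd-7-ene-1α,9α-carbolactone (cis-fused) | CC1=CC(=O)[C@@H]2[C@@](C)(COCc4ccccc4)CC(=O)[C@@H]3C(=O)O[C@@]1(CCOCc5ccccc5)[C@]23C | intermediate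
16 | dilithium C1,C2/C5,C6 bis-enolate of 15 | CC1=CC([O-])=C2[C@@](C)(COCc4ccccc4)CC([O-])=C3C(=O)O[C@@]1(CCOCc5ccccc5)[C@]23C.[Li+].[Li+] | intermediate
17 | 12,19-bis(benzyloxy)-2,6-dioxo-13,14,15,16-tetranorlabd-7-ene-1α,9α-carbolactone (5α-H, trans-fused) | CC1=CC(=O)[C@H]2[C@@](C)(COCc4ccccc4)CC(=O)[C@@H]3C(=O)O[C@@]1(CCOCc5ccccc5)[C@]23C | intermediate
18 | 12,19-bis(benzyloxy)-2,6-dioxo-13,14,15,16-tetranorlabd-8-ene-1α-carboxylic acid | CC1=C(CCOCc3ccccc3)[C@@]2(C)[C@@H](C(=O)O)C(=O)C[C@](C)(COCc4ccccc4)[C@@H]2C(=O)C1 | intermediate
19 | 12,19-bis(benzyloxy)-13,14,15,16-tetranorlabd-8-ene-2,6-dione | CC1=C(CCOCc3ccccc3)[C@@]2(C)CC(=O)C[C@](C)(COCc4ccccc4)[C@@H]2C(=O)C1 | intermediate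
20 | 13,14,15,16-tetranorlabd-8-ene-2α,6α,12,19-tetrol | CC1=C(CCO)[C@@]2(C)C[C@@H](O)C[C@](C)(CO)[C@@H]2[C@@H](O)C1 | intermediate
21 | 12-iodo-13,14,15,16-tetranorlabd-8-ene-2α,6α,19-triol | CC1=C(CCI)[C@@]2(C)C[C@@H](O)C[C@](C)(CO)[C@@H]2[C@@H](O)C1 | intermediate
22 | 4-bromofuran-2(5H)-one | BrC1=CC(=O)OC1 | starting material
23 | 2α,6α,19-trihydroxylabda-8,13-dien-15,16-olide | CC1=C(CCC2=CC(=O)OC2)[C@@]2(C)C[C@@H](O)C[C@](C)(CO)[C@@H]2[C@@H](O)C1 | target

**Step count**

Total steps: 13. Longest linear sequence: 11 steps (steps 3 to 13, from benzyl propargyl ether 5).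

**Steps most likely to fail**

Step 8 (proposed new method). The second conjugate addition may stall at the mono-adduct because the dienamine cannot engage the hindered β,β-disubstituted enone, or the mono-adduct may revert by retro-Michael opening and lose enantiopurity. The fallback separates the two events and uses classical stoichiometric enamine chemistry. It sets out from 13: the squaramide-catalysed desymmetrising Michael addition is run alone and the mono-Michael lactone 14 is isolated. 14 is then condensed with pyrrolidine (TsOH cat., benzene, water removal) to the preformed pyrrolidine cross-dienamine F1, which is heated to effect the intramolecular enamine Michael addition and hydrolysed with aqueous AcOH. The fallback comes back to the route at 15.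

Step 9. Protonation of the dienolate may occur from the β face, or deprotonation may take place at the C8 methyl (γ) instead of the hindered C5–H, returning 15 or its deconjugated isomer. The fallback replaces the irreversible kinetic quench by thermodynamic control. It sets out from 15, which is equilibrated at C5 through reversible enolisation with DBU in PhMe at 60 °C (only C5 can enolise while C7 is sp2). The trans-fused ketone is separated and recovered 15 is resubmitted. The fallback comes back at 17 and makes no new compound; it helps only if the trans-fused isomer is the more stable one, which is not established.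

Step 13. The bromobutenolide may be reduced or homocoupled by zinc and nickel faster than it captures the alkyl radical, or the alkyl iodide may be lost by protodehalogenation or elimination. The fallback is a B-alkyl Suzuki–Miyaura route. It sets out from 21, which is dehydroiodinated with KOt-Bu in THF at 0 °C to the conjugated diene triol F2. The terminal vinyl group of F2 is hydroborated chemoselectively with excess 9-BBN (the hydroxyls are borylated in the flask) to give the alkylborane F3. F3 is coupled in the same flask with 22 (Pd(dppf)Cl2, Cs2CO3, DMF–H2O, 50 °C); the borinates are cleaved on work-up. The fallback comes back at 23.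

Further compounds
F1 | step 8 | pyrrolidine cross-conjugated dienamine of 14 (N on C6, C5=C6 and C7=C8) | CC1=CC(N5CCCC5)=C[C@]2(C)[C@H](C(=O)/C=C(C)\COCc3ccccc3)C(=O)O[C@]12CCOCc4ccccc4
F0 | step 9 | none | none
F2 | step 13 | 13,14,15,16-tetranorlabda-8,11-diene-2α,6α,19-triol | CC1=C(C=C)[C@@]2(C)C[C@@H](O)C[C@](C)(CO)[C@@H]2[C@@H](O)C1
F3 | step 13 | C12 B-alkyl-9-BBN derivative of F2 with the three hydroxyls as 9-BBN borinates | CC1=C(CCB3C4CCCC3CCC4)[C@@]2(C)C[C@@H](OB3C4CCCC3CCC4)C[C@](C)(COB3C4CCCC3CCC4)[C@@H]2[C@@H](OB3C4CCCC3CCC4)C1
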